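**Assumption (one line):** ethyl (R)-4-chloro-3-hydroxybutanoate is taken as a cheap bulk chiral building block; ring locants below follow the target: C1 = C(CH3)(chlorovinyl), C2 = CH2, C3 = C(Cl)(CH2Br), C4 = CHCl, C5 = CH2, C6 = CHCl; carbon-donating reagents are numbered as starting materials.

## Retrosynthetic overview

1. 16 ⇒ 15: electrochemical Br–Cl addition across the exocyclic C3=CH2 (tertiary C–Cl plus CH2Br, the last stereocentre).
2. C4–Cl and C6–Cl (both cis to the chlorovinyl) ⇒ two hydroxyls on the opposite face, each replaced with inversion; the C4–OH comes from OH-directed epoxidation of the ring alkene and epoxide → exocyclic allylic alcohol isomerisation.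
3. (E)-Chlorovinyl ⇒ ester (DIBAL, then Takai).
4. Cyclohexene (the only ring, formed once, in step 4) ⇒ RCM of an allyl/methallyl diene.
5. Quaternary C1 ⇒ double Frater–Seebach alkylation of ethyl (S)-3-hydroxyhex-5-enoate ⇐ ethyl (R)-4-chloro-3-hydroxybutanoate (the only purchased stereocentre).

## Forward route

**Step 1**
Reactants: 1 ethyl (R)-4-chloro-3-hydroxybutanoate; 2 vinylmagnesium bromide
Product: 3 ethyl (S)-3-hydroxyhex-5-enoate
Conditions: 2 (2.5 equiv), CuI (10 mol %), THF, −40 → −10 °C
Reagents that add atoms: vinylmagnesium bromide, C=C[Mg]Br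
Why: Copper-catalysed Grignard opening of the epoxide formed in situ from the magnesium chlorohydrinate occurs at the CH2 terminus, so the purchased stereocentre is untouched (R → S is a CIP priority change only).

**Step 2**
Reactants: 3; 4 iodomethane
Product: 5 ethyl (2S,3S)-3-hydroxy-2-methylhex-5-enoate
Conditions: LDA (2.2 equiv), THF, −78 → −30 °C; MeI, DMPU, −78 → −20 °C
Reagents that add atoms: iodomethane, CI
Why: Frater–Seebach alkylation: the lithium-chelated alkoxide/enolate dianion is methylated on the face anti to the carbinol substituent, giving the 2,3-anti ester.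

**Step 3**
Reactants: 5; 6 3-bromo-2-methylprop-1-ene
Product: 7 ethyl (2S,3S)-3-hydroxy-2-methyl-2-(2-methylprop-2-en-1-yl)hex-5-enoate
Conditions: LDA (2.3 equiv), THF, −78 → −20 °C; 6, DMPU, −40 → 0 °C
Reagents that add atoms: 3-bromo-2-methylprop-1-ene, C=C(C)CBr
Why: Second Frater–Seebach alkylation: the electrophile again enters anti to the alkoxide, so methallyl ends anti and methyl syn to OH, setting the all-carbon quaternary centre (future C1) under control of the purchased carbinol.

**Step 4**
Reactants: 7
Product: 8 ethyl (1S,6S)-6-hydroxy-1,3-dimethylcyclohex-3-ene-1-carboxylate (OH cis to the C1 methyl, trans to CO2Et)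
Conditions: Grubbs II (3 mol %), CH2Cl2, 40 °C
Reagents that add atoms: none
Why: Ring-closing metathesis of the allyl and methallyl arms (loss of ethylene) forms the only ring as a trisubstituted cyclohexene without touching either stereocentre.

**Step 5**
Reactants: 8
Product: 9 ethyl (1S,3S,4S,6R)-4-hydroxy-1,3-dimethyl-7-oxabicyclo[4.1.0]heptane-3-carboxylate (epoxide oxygen cis to OH)
Conditions: VO(acac)2 (2 mol %), t-BuOOH, CH2Cl2, 0 °C → rt
Reagents that add atoms: tert-butyl hydroperoxide, CC(C)(C)OO
Why: Hydroxyl-directed vanadium epoxidation of a homoallylic cyclohexenol delivers oxygen to the alkene face cis to the OH (the face of the C1 methyl), which sets the C4 oxygen on that face.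

**Step 6**
Reactants: 9
Product: 10 ethyl (1S,3R,4R,6R)-4-chloro-1,3-dimethyl-7-oxabicyclo[4.1.0]heptane-3-carboxylate (Cl cis to CO2Et, trans to the epoxide oxygen)
Conditions: Tf2O, 2,6-lutidine, CH2Cl2, −78 °C; then n-Bu4NCl, −78 → 0 °C
Reagents that add atoms: tetrabutylammonium chloride, [Cl-].CCCC[N+](CCCC)(CCCC)CCCC
Why: SN2 displacement of the secondary triflate by chloride with Walden inversion sets C6–Cl: with the triflate equatorial there is no anti-periplanar β-H (E2 suppressed), the β-ester disfavours ionisation, and chloride enters axially, anti to the axial methyl.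

**Step 7**
Reactants: 10
Product: 11 ethyl (1R,2R,4R)-2-chloro-4-hydroxy-1-methyl-5-methylidenecyclohexane-1-carboxylate
Conditions: Et2Al(TMP) (from Et2AlCl + LiTMP, 3 equiv), toluene, 0 °C
Reagents that add atoms: none
Why: Aluminium-amide epoxide-to-allylic-alcohol isomerisation (syn β-elimination) removes a proton from the methyl group and cleaves the tertiary C–O bond, giving the exocyclic alkene while the C4–O configuration is retained.

**Step 8**
Reactants: 11
Product: 12 (1R,2R,4R)-2-chloro-4-hydroxy-1-methyl-5-methylidenecyclohexane-1-carbaldehyde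
Conditions: DIBAL-H (2.2 equiv), CH2Cl2, −78 °C; Rochelle salt work-up
Reagents that add atoms: none
Why: Low-temperature DIBAL reduction of the hindered α-quaternary ester stops at the tetrahedral aluminate and releases the aldehyde on work-up, leaving C–Cl and the alkene untouched.

**Step 9**
Reactants: 12; 13 chloroform
Product: 14 (1R,4R,5R)-5-chloro-4-[(E)-2-chloroethenyl]-4-methyl-2-methylidenecyclohexan-1-ol
Conditions: CrCl2 (6 equiv), 13 (2 equiv), THF, 65 °C
Reagents that add atoms: chloroform, ClC(Cl)Cl
Why: Takai olefination (gem-dichromium carbenoid) converts the aldehyde into the (E)-chloroalkene and tolerates the free OH and the unactivated C–Cl; it is run before any allylic chloride exists because Cr(II) would reduce one.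

**Step 10**
Reactants: 14
Product: 15 (1R,2R,4S)-2,4-dichloro-1-[(E)-2-chloroethenyl]-1-methyl-5-methylidenecyclohexane
Conditions: PPh3, hexachloroacetone, CH2Cl2, 0 °C
Reagents that add atoms: hexachloroacetone, ClC(Cl)(Cl)C(=O)C(Cl)(Cl)Cl
Why: Appel-type chlorination of the secondary allylic alcohol (axial alkoxyphosphonium, equatorial chloride attack) proceeds by direct SN2 with inversion and without allylic transposition, placing C4–Cl cis to C6–Cl.

**Step 11**
Reactants: 15
Product: 16 violacene, (1R,2S,4R,5R)-1-(bromomethyl)-1,2,4-trichloro-5-[(E)-2-chloroethenyl]-5-methylcyclohexane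
Conditions: divided cell, graphite anode / Pt cathode, constant current (≈5 mA cm⁻², 2.2 F mol⁻¹), Et4NBr (1.1 equiv), Et4NCl (8 equiv), CH2Cl2–HFIP 9:1, −20 °C
Reagents that add atoms: tetraethylammonium bromide, [Br-].CC[N+](CC)(CC)CC; tetraethylammonium chloride, [Cl-].CC[N+](CC)(CC)CC
Why: Proposed new method: anodic oxidation of bromide in a chloride-rich electrolyte (Br⁻ is oxidised before Cl⁻, so no free Cl2 forms) generates BrCl/[BrCl2]⁻ at low steady-state concentration; its electrophilic bromine adds to the exocyclic C=CH2 from the open equatorial face, and chloride, the only abundant nucleophile, opens the bromonium at the tertiary carbon anti and axially (the CH2Br arm relaxes equatorial, whereas the alternative would put CH2Br syn-axial to the chlorovinyl group), giving Markovnikov bromochlorination with C3–Cl cis to C4–Cl and leaving the electron-poor chloroalkene untouched; the closest known reaction types are anodic dibromination and dichlorination of alkenes and chemical bromochlorination with NBS/chloride or R4N⁺ BrCl2⁻ salts.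

## Compound list

1 | ethyl (R)-4-chloro-3-hydroxybutanoate | ClC[C@H](O)CC(=O)OCC | starting material
2 | vinylmagnesium bromide | C=C[Mg]Br | starting material
3 | ethyl (S)-3-hydroxyhex-5-enoate | C=CC[C@H](O)CC(=O)OCC | intermediate
4 | iodomethane | CI | starting material
5 | ethyl (2S,3S)-3-hydroxy-2-methylhex-5-enoate | C=CC[C@H](O)[C@H](C)C(=O)OCC | intermediate
6 | 3-bromo-2-methylprop-1-ene | C=C(C)CBr | starting material
7 | ethyl (2S,3S)-3-hydroxy-2-methyl-2-(2-methylprop-2-en-1-yl)hex-5-enoate | C=CC[C@H](O)[C@](C)(CC(C)=C)C(=O)OCC | intermediate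
8 | ethyl (1S,6S)-6-hydroxy-1,3-dimethylcyclohex-3-ene-1-carboxylate | C[C@]1(C(=O)OCC)CC(C)=CC[C@@H]1O | intermediate
9 | ethyl (1S,3S,4S,6R)-4-hydroxy-1,3-dimethyl-7-oxabicyclo[4.1.0]heptane-3-carboxylate | C[C@]1(C(=O)OCC)C[C@]2(C)O[C@@H]2C[C@@H]1O | intermediate
10 | ethyl (1S,3R,4R,6R)-4-chloro-1,3-dimethyl-7-oxabicyclo[4.1.0]heptane-3-carboxylate | C[C@]1(C(=O)OCC)C[C@]2(C)O[C@@H]2C[C@H]1Cl | intermediate
11 | ethyl (1R,2R,4R)-2-chloro-4-hydroxy-1-methyl-5-methylidenecyclohexane-1-carboxylate | C[C@]1(C(=O)OCC)CC(=C)[C@H](O)C[C@H]1Cl | intermediate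
12 | (1R,2R,4R)-2-chloro-4-hydroxy-1-methyl-5-methylidenecyclohexane-1-carbaldehyde | C[C@]1(C=O)CC(=C)[C@H](O)C[C@H]1Cl | intermediate
13 | chloroform | ClC(Cl)Cl | starting material
14 | (1R,4R,5R)-5-chloro-4-[(E)-2-chloroethenyl]-4-methyl-2-methylidenecyclohexan-1-ol | C[C@]1(/C=C/Cl)CC(=C)[C@H](O)C[C@H]1Cl | intermediate
15 | (1R,2R,4S)-2,4-dichloro-1-[(E)-2-chloroethenyl]-1-methyl-5-methylidenecyclohexane | C[C@]1(/C=C/Cl)CC(=C)[C@@H](Cl)C[C@H]1Cl | intermediate
16 | violacene, (1R,2S,4R,5R)-1-(bromomethyl)-1,2,4-trichloro-5-[(E)-2-chloroethenyl]-5-methylcyclohexane | C[C@]1(/C=C/Cl)C[C@](Cl)(CBr)[C@@H](Cl)C[C@H]1Cl | target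

## Step count and risks

Total steps: 11. Longest linear sequence: 11 (fully linear from 1).

Three steps most likely to fail:

1. **Step 11 (the proposed new method).** Risks are competing dibromide formation, incomplete facial selectivity at C3, and chloride exchange at the allylic C4–Cl in the chloride-rich medium. Fallback (known chemistry, different approach): an oxygen relay from 15. Epoxidise the exocyclic alkene with mCPBA (attack anti to the axial chlorovinyl), open the spiro-epoxide at the tertiary carbon with inversion using TiCl4 to give the tertiary chloride/primary alcohol, then convert CH2OH to CH2Br with CBr4/PPh3.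
2. **Step 6 (invertive chloride displacement next to the quaternary carbon).** Risks are sluggish substitution and elimination to the diene. Fallback: give up backside displacement for a radical C–O → C–Cl exchange. Convert 9 to its mixed oxalate with N-hydroxypyridine-2-thione and photolyse in CCl4 (Barton-type deoxychlorination), then separate the C6 epimers.
3. **Step 7 (epoxide → exocyclic allylic alcohol).** Risks are the endocyclic alkene regioisomer or base attack on the chloride. Fallback: Cp2TiCl-mediated homolytic epoxide opening to the tertiary radical, followed by β-hydrogen loss from the methyl group, to reach the same exocyclic allylic alcohol 11.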